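**Plan**
- Flavanoid numbering is used: O1, C2, C3, C4, ring A = C4a–C8a, ring B = C1'–C6'. The retrosynthesis first opens the C4–O(2') hemiketal bond and removes the O5 methyl group.
- Key cut: the C8–CH2 (prenyl) bond and the C6–CH / O7–CMe2 bonds of the pyran. Ring A is hexasubstituted, with the prenyl carbon C8 para to O5 and the pyran carbon C6 ortho to O7, so both carbon substituents can come from O5-prenyl and O7-(1,1-dimethylpropargyl) ethers by [3,3] shifts.
- Then the C2–O1 bond (Mitsunobu closure) and the C2–C3 bond (aldol) are cut, giving a phloroacetophenone diether and protected 2,6-dihydroxybenzaldehyde.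
- Forward order: ring A ethers, aldol chain, ring C, pyran ring (key step), O5 methylation, then the hemiketal ring last.
- Stereochemistry: C2 (R) comes from a reagent-controlled boron aldol giving the (S)-carbinol, inverted in the Mitsunobu closure; C4 (R) is forced by C2 through the bicyclic bridge.

Key step: step 8

Assumption: the bridged hemiketal is taken to be the preferred ring-chain tautomer of the 2',6'-dihydroxy-5-methoxyflavanone (no 5-OH hydrogen bond holds the C4 carbonyl), so it should form once an ortho phenol of ring B is free.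
Remark: enantiomeric purity would be assayed at 10 and 11 by chiral HPLC against the racemate and, if needed, raised by recrystallisation at one of these stages.

Step 1
Reactants: 1 2,4,6-trihydroxyacetophenone; 2 3-chloro-3-methylbut-1-yne
Product: 3 1-[2,6-dihydroxy-4-(2-methylbut-3-yn-2-yloxy)phenyl]ethanone
Conditions: K2CO3 (1.1 equiv), KI (cat.), CuI (cat.), acetone, reflux, N2
Reagents that add atoms: none
Why: The 4-OH, para to the acetyl group and the only hydroxyl not hydrogen-bonded to it, is the most acidic and accessible phenol, so copper-assisted Williamson-type O-alkylation with the tertiary propargylic chloride should occur there.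

Step 2
Reactants: 3 1-[2,6-dihydroxy-4-(2-methylbut-3-yn-2-yloxy)phenyl]ethanone; 4 prenyl bromide (1-bromo-3-methylbut-2-ene)
Product: 5 1-[2-hydroxy-6-(3-methylbut-2-enyloxy)-4-(2-methylbut-3-yn-2-yloxy)phenyl]ethanone
Conditions: K2CO3 (1.2 equiv), acetone, rt to 40 °C
Reagents that add atoms: none
Why: Williamson etherification of one of the two equivalent ortho hydroxyls should stop at the mono-ether, because the remaining hydroxyl is then locked in a strong hydrogen bond to the carbonyl group.

Step 3
Reactants: 5 1-[2-hydroxy-6-(3-methylbut-2-enyloxy)-4-(2-methylbut-3-yn-2-yloxy)phenyl]ethanone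
Product: 6 1-[2-(tert-butyldimethylsilyloxy)-6-(3-methylbut-2-enyloxy)-4-(2-methylbut-3-yn-2-yloxy)phenyl]ethanone
Conditions: TBSCl, imidazole, DMAP (cat.), DMF, rt to 40 °C
Reagents that add atoms: tert-butyldimethylsilyl chloride, CC(C)(C)[Si](C)(C)Cl
Why: Standard silylation masks the acidic chelated phenol so that the chloroborane of step 5 is used only for enolisation, and the aryl silyl ether can later be removed without touching the methoxymethyl groups.

Step 4
Reactants: 7 2,6-dihydroxybenzaldehyde
Product: 8 2,6-bis(methoxymethoxy)benzaldehyde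
Conditions: NaH, MOMCl, DMF, 0 °C to rt
Reagents that add atoms: chloromethyl methyl ether, COCCl
Why: Both phenoxides are alkylated by the reactive α-chloro ether (Williamson-type acetal formation), giving a non-enolisable aldehyde with acid-labile protection.

Step 5
Reactants: 6 1-[2-(tert-butyldimethylsilyloxy)-6-(3-methylbut-2-enyloxy)-4-(2-methylbut-3-yn-2-yloxy)phenyl]ethanone; 8 2,6-bis(methoxymethoxy)benzaldehyde
Product: 9 (3S)-1-[2-(tert-butyldimethylsilyloxy)-6-(3-methylbut-2-enyloxy)-4-(2-methylbut-3-yn-2-yloxy)phenyl]-3-hydroxy-3-[2,6-bis(methoxymethoxy)phenyl]propan-1-one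
Conditions: (+)-Ipc2BCl (from (−)-α-pinene), Et3N, Et2O, −78 to 0 °C; then 8, −78 to −20 °C; H2O2, MeOH, pH 7 buffer, 0 °C
Reagents that add atoms: none
Why: The methyl ketone has a single enolisable site and its diisopinocampheylboron enolate adds to the aldehyde through a cyclic, reagent-controlled transition state (asymmetric boron aldol of a methyl ketone); the (+)-reagent is expected to direct attack to the Si face of 8 and so set the (3S)-carbinol, the sense to be confirmed by MTPA ester analysis before scale-up since the antipodal reagent is equally available.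

Step 6
Reactants: 9 (3S)-silyl-protected aldol
Product: 10 (3S)-3-hydroxy-1-[2-hydroxy-6-(3-methylbut-2-enyloxy)-4-(2-methylbut-3-yn-2-yloxy)phenyl]-3-[2,6-bis(methoxymethoxy)phenyl]propan-1-one
Conditions: Bu4NF, AcOH, THF, 0 °C
Reagents that add atoms: none
Why: Fluoride cleaves the aryl silyl ether, which is activated by the ortho acyl group, while the acetic acid buffer should suppress retro-aldol cleavage and dehydration of the β-hydroxy ketone.

Step 7
Reactants: 10 (3S)-phenolic β-hydroxy ketone
Product: 11 (2R)-2-[2,6-bis(methoxymethoxy)phenyl]-5-(3-methylbut-2-enyloxy)-7-(2-methylbut-3-yn-2-yloxy)chroman-4-one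
Conditions: PPh3, DIAD, toluene, −20 to 0 °C
Reagents that add atoms: none
Why: Intramolecular Mitsunobu etherification, in which the chelated phenol displaces the alkoxyphosphonium group in a 6-exo-tet closure with inversion, should convert the (3S)-carbinol into C2 (R); the non-polar solvent and low temperature are chosen to disfavour ionisation of the electron-rich benzylic centre.

Step 8
Reactants: 11 (2R)-5-O-prenyl-7-O-(1,1-dimethylpropargyl)-2',6'-bis(methoxymethoxy)flavanone
Product: 13 (2R)-5-hydroxy-2',6'-bis(methoxymethoxy)-8-(3-methylbut-2-enyl)-6'',6''-dimethylpyrano[2'',3'':7,6]flavanone, via 5-hydroxy-8-prenyl-7-O-(1,1-dimethylpropargyl)flavanone 12 (not isolated)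
Conditions: Eu(fod)3 [tris(6,6,7,7,8,8,8-heptafluoro-2,2-dimethyloctane-3,5-dionato)europium] (10 mol%), NaHCO3, degassed PhCl, 70 °C until 11 is consumed; then 130 °C
Reagents that add atoms: none
Why: Eu(fod)3 chelates the C4 carbonyl and O5 and so lowers the barrier of the aromatic Claisen shift of the prenyl group to C6; the crowded 6-(1,1-dimethylallyl)dienone passes the group on to C8 by a Cope shift and enolises, giving 12 with a normal prenyl group para to the freed 5-OH. At 130 °C the aryl dimethylpropargyl ether undergoes a propargyl Claisen shift to C6, the allenyl dienone enolises, and a 1,5-hydrogen shift gives an ortho-quinone methide that closes the pyran by thermal disrotatory oxa-6π electrocyclisation, re-forming the O7–CMe2 bond. The closest known reactions are the Eu(fod)3-promoted para-Claisen–Cope rearrangement of 5-O-prenylflavanones and the thermal conversion of aryl 1,1-dimethylpropargyl ethers into 2,2-dimethylchromenes; both are known individually on this substrate class and are here only run one after the other in the same flask, which has not been tested. No stereocentre is formed, and C2 should be preserved because every stage is neutral and buffered. The step needs C8 rather than C6 for the prenyl group and prenyl transfer before the propargyl shift; the first is driven by steric congestion at the C6 dienone, the second by the fact that only the chelated O5 ether is catalysed at 70 °C while the O7 ether is inert there. Once C8 is filled, C6 is the only unsubstituted ring A carbon, so only the linear pyran can form.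

Step 9
Reactants: 13 (2R)-5-hydroxy pyranoflavanone
Product: 14 (2R)-5-methoxy-2',6'-bis(methoxymethoxy)-8-(3-methylbut-2-enyl)-6'',6''-dimethylpyrano[2'',3'':7,6]flavanone
Conditions: MeI (excess), Ag2O, DMF, rt, dark
Reagents that add atoms: iodomethane, CI
Why: Silver-oxide-mediated O-methylation is essentially neutral, so the chelated 5-OH should be alkylated without enolising C3 or opening ring C by retro-oxa-Michael reaction, which protects C2.

Step 10
Reactants: 14 (2R)-5-methoxy bis(methoxymethyl) ether
Product: 16 (2R,4R)-hemiketal target CNP0170313.2, via open-chain keto diphenol 15 (not isolated)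
Conditions: 3 M aq. HCl, THF, 40 °C (no alcohol co-solvent)
Reagents that add atoms: none
Why: Mild aqueous acid hydrolyses both aryl methoxymethyl acetals, and a freed ortho phenol of ring B then adds to the C4 ketone from the only face the C2–C1' bond allows, closing the dioxabicyclo[3.3.1]nonane hemiketal so that C4 (R) follows from C2 (R); leaving out methanol avoids a mixed methyl ketal, and with O5 methylated and O7 in the pyran no free phenol can cyclise onto the prenyl group.

**Compound list**
1 | 2,4,6-trihydroxyacetophenone | CC(=O)c1c(O)cc(O)cc1O | starting material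
2 | 3-chloro-3-methylbut-1-yne | CC(C)(Cl)C#C | starting material
3 | 1-[2,6-dihydroxy-4-(2-methylbut-3-yn-2-yloxy)phenyl]ethanone | CC(=O)c1c(O)cc(OC(C)(C)C#C)cc1O | intermediate
4 | prenyl bromide (1-bromo-3-methylbut-2-ene) | CC(C)=CCBr | starting material
5 | 1-[2-hydroxy-6-(3-methylbut-2-enyloxy)-4-(2-methylbut-3-yn-2-yloxy)phenyl]ethanone | CC(=O)c1c(O)cc(OC(C)(C)C#C)cc1OCC=C(C)C | intermediate
6 | 1-[2-(tert-butyldimethylsilyloxy)-6-(3-methylbut-2-enyloxy)-4-(2-methylbut-3-yn-2-yloxy)phenyl]ethanone | CC(=O)c1c(O[Si](C)(C)C(C)(C)C)cc(OC(C)(C)C#C)cc1OCC=C(C)C | intermediate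
7 | 2,6-dihydroxybenzaldehyde | O=Cc1c(O)cccc1O | starting material
8 | 2,6-bis(methoxymethoxy)benzaldehyde | O=Cc1c(OCOC)cccc1OCOC | intermediate
9 | (3S)-1-[2-(tert-butyldimethylsilyloxy)-6-(3-methylbut-2-enyloxy)-4-(2-methylbut-3-yn-2-yloxy)phenyl]-3-hydroxy-3-[2,6-bis(methoxymethoxy)phenyl]propan-1-one | CC(C)=CCOc1cc(OC(C)(C)C#C)cc(O[Si](C)(C)C(C)(C)C)c1C(=O)C[C@H](O)c1c(OCOC)cccc1OCOC | intermediate
10 | (3S)-3-hydroxy-1-[2-hydroxy-6-(3-methylbut-2-enyloxy)-4-(2-methylbut-3-yn-2-yloxy)phenyl]-3-[2,6-bis(methoxymethoxy)phenyl]propan-1-one | CC(C)=CCOc1cc(OC(C)(C)C#C)cc(O)c1C(=O)C[C@H](O)c1c(OCOC)cccc1OCOC | intermediate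
11 | (2R)-2-[2,6-bis(methoxymethoxy)phenyl]-5-(3-methylbut-2-enyloxy)-7-(2-methylbut-3-yn-2-yloxy)chroman-4-one | CC(C)=CCOc1cc(OC(C)(C)C#C)cc2c1C(=O)C[C@@H](O2)c1c(OCOC)cccc1OCOC | intermediate
12 | (2R)-2-[2,6-bis(methoxymethoxy)phenyl]-5-hydroxy-8-(3-methylbut-2-enyl)-7-(2-methylbut-3-yn-2-yloxy)chroman-4-one | Oc1cc(OC(C)(C)C#C)c(CC=C(C)C)c2c1C(=O)C[C@@H](O2)c1c(OCOC)cccc1OCOC | intermediate
13 | (2R)-5-hydroxy-2',6'-bis(methoxymethoxy)-8-(3-methylbut-2-enyl)-6'',6''-dimethylpyrano[2'',3'':7,6]flavanone | Oc1c2c(c(CC=C(C)C)c3c1C(=O)C[C@@H](O3)c1c(OCOC)cccc1OCOC)OC(C)(C)C=C2 | intermediate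
14 | (2R)-5-methoxy-2',6'-bis(methoxymethoxy)-8-(3-methylbut-2-enyl)-6'',6''-dimethylpyrano[2'',3'':7,6]flavanone | COc1c2c(c(CC=C(C)C)c3c1C(=O)C[C@@H](O3)c1c(OCOC)cccc1OCOC)OC(C)(C)C=C2 | intermediate
15 | (2R)-2',6'-dihydroxy-5-methoxy-8-(3-methylbut-2-enyl)-6'',6''-dimethylpyrano[2'',3'':7,6]flavanone (open keto form) | COc1c2c(c(CC=C(C)C)c3c1C(=O)C[C@@H](O3)c1c(O)cccc1O)OC(C)(C)C=C2 | intermediate
16 | (2R,4R)-4,2'-epoxy-4,6'-dihydroxy-5-methoxy-8-(3-methylbut-2-enyl)-6'',6''-dimethylpyrano[2'',3'':7,6]flavan (CNP0170313.2) | COc1c2c(c(CC=C(C)C)c3c1[C@@]1(O)C[C@@H](O3)c3c(O)cccc3O1)OC(C)(C)C=C2 | target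

**Step count:** 10 steps in total; the longest linear sequence is 9 steps (steps 1, 2, 3, 5, 6, 7, 8, 9, 10 from compound 1).

**Steps most likely to fail**

Step 8. The C6 dienone may enolise before the Cope relay and leave a reverse-prenyl group on C6; the propargyl ether may begin to rearrange before C8 is filled and give the angular pyran; or prolonged heating with the Lewis acid may ionise the C2–O1 bond and erode the configuration. The fallback separates the two events and changes the mechanism of the second one. It sets out from 11, runs only the Eu(fod)3 stage at 65–70 °C and isolates 12 by chromatography, so that the ring A regiochemistry is fixed before any chromene can form. The pyran is then closed at room temperature by 6-endo hydroarylation of the terminal alkyne at C6 with the cationic gold complex Ph3PAuNTf2 in CH2Cl2, a known route from aryl propargyl ethers to 2H-chromenes. It returns to the route at 13 and makes no compound outside the list (F0).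

Step 5. The boat-like transition state of a methyl ketone boron enolate may discriminate poorly between the aldehyde faces, and enolisation of the hindered di-ortho-substituted ketone may be slow enough for the chloroborane to reduce a carbonyl group instead. The fallback replaces the stoichiometric chiral boron enolate by a catalytic Mukaiyama aldol. It sets out from 6, which with TMSOTf and Et3N in CH2Cl2 at 0 °C should give the trimethylsilyl enol ether F1. F1 is added to 8 at −78 °C in CH2Cl2 with SiCl4 activated by a chiral binaphthyldiamine-derived bisphosphoramide Lewis base (5 mol%) and i-Pr2NEt, followed by buffered KF/NaHCO3 work-up. It returns to the route at 9.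

Step 7. The activated 2,6-dialkoxybenzylic alcohol may ionise before the phenol attacks, which would erode the configuration, or it may eliminate to the chalcone. The fallback gives up stereospecific substitution and sets C2 by resolution. It sets out from 5 and 8: Claisen–Schmidt condensation (KOH, EtOH, rt) should give the 2'-hydroxychalcone F2, and oxa-Michael closure (NaOAc, EtOH, reflux) the racemic flavanone F3. Kinetic resolution by asymmetric transfer hydrogenation (one enantiomer of Cp*RhCl(TsDPEN), chosen so that the (2S)-ketone reacts, HCO2H/Et3N, EtOAc, rt, to about half conversion) should reduce the (2S)-enantiomer to the cis-flavan-4-ol F4, which is removed by chromatography. The unreacted (2R)-flavanone returns to the route at 11.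

**Further compounds**
F0 | step 8 | none | none
F1 | step 5 | tert-butyldimethyl{3-(3-methylbut-2-enyloxy)-5-(2-methylbut-3-yn-2-yloxy)-2-[1-(trimethylsilyloxy)ethenyl]phenoxy}silane | C=C(O[Si](C)(C)C)c1c(O[Si](C)(C)C(C)(C)C)cc(OC(C)(C)C#C)cc1OCC=C(C)C
F2 | step 7 | (E)-1-[2-hydroxy-6-(3-methylbut-2-enyloxy)-4-(2-methylbut-3-yn-2-yloxy)phenyl]-3-[2,6-bis(methoxymethoxy)phenyl]prop-2-en-1-one | CC(C)=CCOc1cc(OC(C)(C)C#C)cc(O)c1C(=O)/C=C/c1c(OCOC)cccc1OCOC
F3 | step 7 | racemic 2-[2,6-bis(methoxymethoxy)phenyl]-5-(3-methylbut-2-enyloxy)-7-(2-methylbut-3-yn-2-yloxy)chroman-4-one | CC(C)=CCOc1cc(OC(C)(C)C#C)cc2c1C(=O)CC(O2)c1c(OCOC)cccc1OCOC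
F4 | step 7 | (2S,4S)-2-[2,6-bis(methoxymethoxy)phenyl]-5-(3-methylbut-2-enyloxy)-7-(2-methylbut-3-yn-2-yloxy)chroman-4-ol | CC(C)=CCOc1cc(OC(C)(C)C#C)cc2c1[C@@H](O)C[C@H](O2)c1c(OCOC)cccc1OCOC
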